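**Retrosynthetic overview**
1. Target ⇐ fully protected flavone; the last events are hydrogenolysis of the ring A benzyl ethers, then methanolic HCl cleavage of the ring B MOM acetals.
2. Protected flavone ⇐ C2–C1' bond: a ring A/C chromone (C2–H) plus a ring B benzoic acid, joined by a proposed decarboxylative oxidative Heck-type C2-arylation (the new step).
3. Chromone ⇐ ring C closure by the enaminone method on a 2-hydroxy-4,6-bis(benzyloxy)-3,5-dimethoxyacetophenone, whose two OMe groups come from dibromination and Ullmann methanolysis of dibenzylated phloroacetophenone.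
4. Ring B acid ⇐ directed ortho-lithiation and carboxylation of bis-MOM-protected methoxyhydroquinone, at the carbon between OMe and OMOM.
5. Ring order: rings A and B are bought as benzenes; ring C is built on ring A first; ring B is attached last.

Assumption: the target has no stereocentre and its aryl–chromone axis rotates freely, so it is achiral and "single enantiomer" calls for no stereocontrol.
Assumption: phenoxide salts that exist only under the basic reaction conditions are counted with their parent phenols.

**Route**

Step 1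
Reactants: 1 2-methoxybenzene-1,4-diol (methoxyhydroquinone)
Product: 2 2-methoxy-1,4-bis(methoxymethoxy)benzene
Conditions: NaH (2.4 equiv), MOMCl (2.4 equiv), DMF, 0 °C to rt, Ar
Reagents that add atoms: chloromethyl methyl ether (MOMCl), COCCl
Why: Double Williamson-type O-alkylation of the hydroquinone bis-phenoxide with the reactive α-chloro ether gives the bis-MOM acetal, which masks the oxidation-prone hydroquinone and supplies a strong ortho-directing group for step 2.

Step 2
Reactants: 2 2-methoxy-1,4-bis(methoxymethoxy)benzene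
Product: 5 2-methoxy-3,6-bis(methoxymethoxy)benzoic acid, via aryllithium 3 (not isolated), via lithium carboxylate 4 (not isolated)
Conditions: n-BuLi (1.15 equiv), THF, 0 °C, 1 h; CO2 (g), −78 °C to rt; cold 1 M HCl to pH 3
Reagents that add atoms: carbon dioxide, O=C=O
Why: Directed ortho-metalation takes place at the one ring position flanked by two coordinating oxygens (between OMe and OMOM), as is known for 1,2,4-trialkoxybenzenes, and the aryllithium is trapped by CO2 to give the carboxylate, which cold dilute acid protonates without touching the MOM acetals.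

Step 3
Reactants: 6 1-(2,4,6-trihydroxyphenyl)ethan-1-one (phloroacetophenone)
Product: 7 1-[2,4-bis(benzyloxy)-6-hydroxyphenyl]ethan-1-one
Conditions: BnBr (2.05 equiv), K2CO3 (2.2 equiv), acetone, reflux
Reagents that add atoms: benzyl bromide, BrCc1ccccc1
Why: Williamson etherification with two equivalents of BnBr leaves one ortho-hydroxyl free because it is tied up in a strong hydrogen bond to the acetyl carbonyl and is the least nucleophilic of the three.

Step 4
Reactants: 7 1-[2,4-bis(benzyloxy)-6-hydroxyphenyl]ethan-1-one
Product: 8 1-[2,4-bis(benzyloxy)-3,5-dibromo-6-hydroxyphenyl]ethan-1-one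
Conditions: NBS (2.1 equiv), CH2Cl2, 0 °C to rt, dark
Reagents that add atoms: N-bromosuccinimide, O=C1CCC(=O)N1Br
Why: Electrophilic aromatic bromination fills the only two free ring positions, both strongly activated (ortho or para to the free phenol and flanked by ether oxygens), while the benzyl rings and the acetyl group are untouched at 0 °C.

Step 5
Reactants: 8 1-[2,4-bis(benzyloxy)-3,5-dibromo-6-hydroxyphenyl]ethan-1-one
Product: 9 1-[2,4-bis(benzyloxy)-6-hydroxy-3,5-dimethoxyphenyl]ethan-1-one
Conditions: NaOMe (10 equiv), CuBr (30 mol %), DMF–MeOH, 110 °C; then dilute HCl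
Reagents that add atoms: sodium methoxide, [Na+].[O-]C
Why: Ullmann-type methanolysis (C–O coupling of aryl bromides with methoxide, catalysed by monovalent copper) replaces both bromides by OMe, a reaction well established for ortho-bromophenols and 2,6-dioxygenated bromoarenes, and the benzyl ethers and the ketone tolerate it.

Step 6
Reactants: 9 1-[2,4-bis(benzyloxy)-6-hydroxy-3,5-dimethoxyphenyl]ethan-1-one
Product: 11 5,7-bis(benzyloxy)-6,8-dimethoxy-4H-chromen-4-one, via enaminone 10 (not isolated)
Conditions: Me2NCH(OMe)2 (3 equiv), toluene, 100 °C; evaporate; conc. HCl, CH2Cl2, rt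
Reagents that add atoms: N,N-dimethylformamide dimethyl acetal, COC(OC)N(C)C
Why: Condensation of the methyl ketone with the amide acetal gives the β-(dimethylamino)enone, and acid then triggers intramolecular oxa-Michael addition of the free phenol and loss of dimethylamine to close ring C (the enaminone route to 2,3-unsubstituted chromones).

Step 7
Reactants: 11 5,7-bis(benzyloxy)-6,8-dimethoxy-4H-chromen-4-one; 5 2-methoxy-3,6-bis(methoxymethoxy)benzoic acid (2 equiv)
Product: 12 5,7-bis(benzyloxy)-6,8-dimethoxy-2-[2-methoxy-3,6-bis(methoxymethoxy)phenyl]-4H-chromen-4-one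
Conditions: Pd(OCOCF3)2 (20 mol %), Ag2CO3 (3 equiv), DMSO–DMF (1:20), 110 °C
Reagents that add atoms: none
Why: Proposed new method: a decarboxylative oxidative Heck-type C2–H arylation of a chromone, in which the di-ortho-alkoxy pattern of acid 5 (the pattern that makes benzoic acids lose CO2 readily on divalent palladium) delivers an arylpalladium trifluoroacetate that inserts C2=C3 of 11 with the aryl group going to C2 (favoured by both the enone and the enol-ether polarisation), the C3 palladium enolate epimerises and undergoes β-hydride elimination to the flavone, and Ag2CO3 returns zerovalent palladium to the divalent state; the closest known reaction types are the decarboxylative Heck olefination of electron-rich ortho-substituted benzoic acids under divalent palladium and Ag2CO3, and the oxidative Heck-type C2-arylation of chromones with arylboronic acids.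

Step 8
Reactants: 12 5,7-bis(benzyloxy)-6,8-dimethoxy-2-[2-methoxy-3,6-bis(methoxymethoxy)phenyl]-4H-chromen-4-one
Product: 13 5,7-dihydroxy-6,8-dimethoxy-2-[2-methoxy-3,6-bis(methoxymethoxy)phenyl]-4H-chromen-4-one
Conditions: H2 (1 atm), 10% Pd/C, EtOAc–MeOH, rt
Reagents that add atoms: none
Why: Catalytic hydrogenolysis cleaves the two benzylic C–O bonds under neutral conditions that leave the MOM acetals, the methyl ethers and the hindered, vinylogous-ester C2=C3 bond of the flavone intact when the reaction is stopped at full conversion.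

Step 9
Reactants: 13 5,7-dihydroxy-6,8-dimethoxy-2-[2-methoxy-3,6-bis(methoxymethoxy)phenyl]-4H-chromen-4-one
Product: 14 5,7-dihydroxy-2-(3,6-dihydroxy-2-methoxyphenyl)-6,8-dimethoxy-4H-chromen-4-one (5,7,3',6'-tetrahydroxy-6,8,2'-trimethoxyflavone)
Conditions: HCl (1.25 M in MeOH), degassed, 45 °C, Ar
Reagents that add atoms: none
Why: Acid-catalysed acetal exchange with methanol removes both MOM groups as dimethoxymethane, while aryl methyl ethers and the pyranone ring are stable to dilute HCl and the symmetric substitution of ring A means that even a Wessely–Moser ring opening and reclosure could only return the same flavone.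

**Compound list**
1 | 2-methoxybenzene-1,4-diol (methoxyhydroquinone) | COc1cc(O)ccc1O | starting material
2 | 2-methoxy-1,4-bis(methoxymethoxy)benzene | COCOc1ccc(OCOC)c(OC)c1 | intermediate
3 | [2-methoxy-3,6-bis(methoxymethoxy)phenyl]lithium | [Li]c1c(OC)c(OCOC)ccc1OCOC | intermediate
4 | lithium 2-methoxy-3,6-bis(methoxymethoxy)benzoate | [Li+].[O-]C(=O)c1c(OC)c(OCOC)ccc1OCOC | intermediate
5 | 2-methoxy-3,6-bis(methoxymethoxy)benzoic acid | OC(=O)c1c(OC)c(OCOC)ccc1OCOC | intermediate
6 | 1-(2,4,6-trihydroxyphenyl)ethan-1-one (phloroacetophenone) | CC(=O)c1c(O)cc(O)cc1O | starting material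
7 | 1-[2,4-bis(benzyloxy)-6-hydroxyphenyl]ethan-1-one | CC(=O)c1c(O)cc(OCc2ccccc2)cc1OCc1ccccc1 | intermediate
8 | 1-[2,4-bis(benzyloxy)-3,5-dibromo-6-hydroxyphenyl]ethan-1-one | CC(=O)c1c(O)c(Br)c(OCc2ccccc2)c(Br)c1OCc1ccccc1 | intermediate
9 | 1-[2,4-bis(benzyloxy)-6-hydroxy-3,5-dimethoxyphenyl]ethan-1-one | CC(=O)c1c(O)c(OC)c(OCc2ccccc2)c(OC)c1OCc1ccccc1 | intermediate
10 | (2E)-1-[2,4-bis(benzyloxy)-6-hydroxy-3,5-dimethoxyphenyl]-3-(dimethylamino)prop-2-en-1-one | CN(C)/C=C/C(=O)c1c(O)c(OC)c(OCc2ccccc2)c(OC)c1OCc1ccccc1 | intermediate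
11 | 5,7-bis(benzyloxy)-6,8-dimethoxy-4H-chromen-4-one | O=c1ccoc2c(OC)c(OCc3ccccc3)c(OC)c(OCc3ccccc3)c12 | intermediate
12 | 5,7-bis(benzyloxy)-6,8-dimethoxy-2-[2-methoxy-3,6-bis(methoxymethoxy)phenyl]-4H-chromen-4-one | COCOc1ccc(OCOC)c(OC)c1-c1cc(=O)c2c(OCc3ccccc3)c(OC)c(OCc3ccccc3)c(OC)c2o1 | intermediate
13 | 5,7-dihydroxy-6,8-dimethoxy-2-[2-methoxy-3,6-bis(methoxymethoxy)phenyl]-4H-chromen-4-one | COCOc1ccc(OCOC)c(OC)c1-c1cc(=O)c2c(O)c(OC)c(O)c(OC)c2o1 | intermediate
14 | 5,7-dihydroxy-2-(3,6-dihydroxy-2-methoxyphenyl)-6,8-dimethoxy-4H-chromen-4-one (5,7,3',6'-tetrahydroxy-6,8,2'-trimethoxyflavone) | COc1c(O)ccc(O)c1-c1cc(=O)c2c(O)c(OC)c(O)c(OC)c2o1 | target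

**Totals and risks**
Total step count: 9. Longest linear sequence: 7 steps (6 → 7 → 8 → 9 → 11 → 12 → 13 → 14, steps 3 to 9); the ring B branch (steps 1 and 2) joins at step 7.

The three steps most likely to fail:

(a) Step 7, the proposed new step. The likely failures are protodecarboxylation of 5 back to 2 (recoverable and re-usable in step 2), a conjugate-addition product (flavanone) in place of the Heck product, and slow insertion of the di-ortho-substituted arylpalladium. The fallback uses known chemistry (directed zincation of chromones followed by Negishi cross-coupling), sets out from chromone 11 and comes back to the route at 12. Aryllithium 3, made as in step 2, is quenched with I2 (THF, −78 °C) to give 2-iodo-3-methoxy-1,4-bis(methoxymethoxy)benzene F1. Chromone 11 is zincated at C2 with TMPZnCl·LiCl in the presence of MgCl2 (THF, 25 °C) to give [5,7-bis(benzyloxy)-6,8-dimethoxy-4-oxo-4H-chromen-2-yl]zinc chloride F2. F2 is coupled in the same flask with F1 (Pd(OAc)2, SPhos, THF, 50 °C) to give 12.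

(b) Step 5, the double Ullmann methanolysis at two hindered positions, where hydrodebromination is the usual failure. The fallback forms the C–O bonds as hydroxyls first and methylates afterwards; it sets out from dibromide 8 and comes back at 9. Hydroxylation of both C–Br bonds (Pd2(dba)3, tBuXPhos, KOH, dioxane–H2O, 100 °C, Ar) gives 1-[2,4-bis(benzyloxy)-3,5,6-trihydroxyphenyl]ethan-1-one F3. The two new, non-chelated hydroxyls are then methylated selectively (MeI 2.1 equiv, K2CO3, acetone, rt, Ar) to give 9, the hydroxyl hydrogen-bonded to the acetyl group staying free.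

(c) Step 9, where the oxidation-prone hydroquinone of ring B is set free in acidic solution in the last operation. The fallback reverses the end-game so that the final step is a neutral hydrogenolysis; it sets out from 12 and comes back at 14. The MOM acetals are cleaved first (HCl 1.25 M in MeOH–THF, 40 °C) to give 5,7-bis(benzyloxy)-2-(3,6-dihydroxy-2-methoxyphenyl)-6,8-dimethoxy-4H-chromen-4-one F4. F4 is then debenzylated (H2 1 atm, 10% Pd/C, EtOAc, rt) and 14 is isolated by filtration and evaporation under Ar.

Further compounds
F1 | step 7 | 2-iodo-3-methoxy-1,4-bis(methoxymethoxy)benzene | COCOc1ccc(OCOC)c(OC)c1I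
F2 | step 7 | [5,7-bis(benzyloxy)-6,8-dimethoxy-4-oxo-4H-chromen-2-yl]zinc chloride | Cl[Zn]c1cc(=O)c2c(OCc3ccccc3)c(OC)c(OCc3ccccc3)c(OC)c2o1
F3 | step 5 | 1-[2,4-bis(benzyloxy)-3,5,6-trihydroxyphenyl]ethan-1-one | CC(=O)c1c(O)c(O)c(OCc2ccccc2)c(O)c1OCc1ccccc1
F4 | step 9 | 5,7-bis(benzyloxy)-2-(3,6-dihydroxy-2-methoxyphenyl)-6,8-dimethoxy-4H-chromen-4-one | COc1c(O)ccc(O)c1-c1cc(=O)c2c(OCc3ccccc3)c(OC)c(OCc3ccccc3)c(OC)c2o1
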